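All constants are those of an exercise, and the outcome is calculated.

**Short-lived reagent.** 2.2 s is the half-life of the coupling partner by its own decomposition, so the time allowed held about 415 such half-lives. On the free catalyst, the partner also couples with either substrate and the catalyst comes back. The partner can also turn free catalyst into spent catalyst.

left-handed substrate 5.0 mM; coupling partner 10.0 mM; free catalyst 0.65 mM (in portions, 2); right-handed substrate 5.0 mM; time 15 min; the portions of free catalyst follow each other after 0.40 s, the first at the start

- at 15 min, what has stopped the reaction, if anything has (it is still moving / no working catalyst is left / the coupling partner has run out first / all of the left-handed substrate has reacted)
- part of the left-handed substrate and right-handed substrate together gone at 15 min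
- the left-handed product standing at 15 min, as a percentage of the left-handed substrate and right-handed substrate together charged
- the right-handed substrate standing at 15 min, as a percentage of the left-handed substrate and right-handed substrate together charged

**Bench rule.** I first counted equivalents: the partner charge of 10.0 mM matched the 10.0 mM of substrate, which allowed left-handed product up to 50.0%. That count assumed that coupling outran decomposition. With the whole charges present, the partner's half-life by left-handed coupling was 5.92 s, or 2.74 times its decomposition half-life, so this flask lay past that border.

**Loss ratio.** Left-handed coupling and catalyst loss both run on the product of partner and free catalyst. The natural logarithm of the left-handed substrate therefore falls by Λ, the loss ratio, for each unit of catalyst spent: Λ is 36000 /M²/s over 37 /M/s, or 0.973 /mM. The partner's concentration integrated over time is at most its charge times its decomposition lifetime, so I reckoned that in this flask at least 31.5% of the catalyst survived and at most 0.445 mM was spent. In this flask, I reckoned that at least 64.8% of the left-handed substrate stayed. With the selectivity factor of 5.07, at least 91.8% of the right-handed substrate stayed in this flask, so its conversion was at most 21.7%.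

**The forecast.** The forecast said the coupling partner has run out first, with conversion 18.4% (17% to 20%), left-handed product 15% and right-handed substrate 46.6%, as the reaction “stops well short of full conversion”. My ceiling stood above its conversion.

**The flask.** The simulation gave the coupling partner has run out first, with conversion 18.4%, left-handed product 15.0% and right-handed substrate 46.6%.

    coupling partner + free catalyst + right-handed substrate → free catalyst + right-handed product (k1 = 7100 /M²/s)
    coupling partner + free catalyst + left-handed substrate → free catalyst + left-handed product (k2 = 36000 /M²/s)
    coupling partner → decomposed reagent (k3 = 0.32 /s)
    coupling partner + free catalyst → spent catalyst (k4 = 37 /M/s)

**Spent share.** In this flask, the 2.2 s decomposition half-life stood against 5.92 s for left-handed coupling at whole charges. At 15.0 min it held 7.79 mM of decomposed reagent and 0% of its partner, while 44% of the catalyst could still turn over. Its spent catalyst of 0.367 mM gives, through Λ, 70.0% of the left-handed substrate left, and the flask held 70% of that charge. The neighbour with 4.0 mM of partner ended with 26.4% of its catalyst spent, which gives 84.6%, and that neighbour held 85% of its left-handed substrate charge.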